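I want to know which flask holds the most links at 25 min, and how many, given that the earlier runs show links being lost again.

| setting | delta | zeta | eta | gamma | Wednesday's | Sunday's | Saturday's |
|---|---|---|---|---|---|---|---|
| first end groups | 0.13 M | 0.13 M | 0.13 M | 0.26 M | 0.13 M | 0.13 M (fed, over 20 min) | 0.13 M |
| second end groups | 0.98 equiv | 1.4 equiv | 2.2 equiv | 0.98 equiv | 0.980 equiv (fed, over 20 min) | 0.980 equiv | 0.980 equiv |
| remark | run made earlier | run made earlier | run made earlier | run made earlier | all else is in the flask from the start; the feed brings no volume worth counting | all else is in the flask from the start; the feed brings no volume worth counting | everything together at the start |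
| time |  |  |  |  | 25 min | 25 min | 25 min |

| run | time / min | links / % | first end groups / % |
|---|---|---|---|
| delta | 2.50 | 43.3 | 44.7 |
| delta | 5.00 | 39.1 | 30.3 |
| delta | 8.00 | 29.3 | 22.5 |
| delta | 10.0 | 25.9 | 17.7 |
| delta | 12.0 | 22.0 | 15.1 |
| delta | 15.0 | 17.0 | 14.3 |
| zeta | 3.00 | 54.1 | 28.1 |
| zeta | 6.00 | 45.8 | 14.2 |
| zeta | 10.0 | 29.4 | 5.8 |
| zeta | 12.0 | 26.3 | 6.2 |
| zeta | 15.0 | 18.6 | 6.7 |
| zeta | 20.0 | 10.4 | 2.0 |
| eta | 1.50 | 61.6 | 28.5 |
| eta | 2.50 | 65.5 | 15.5 |
| eta | 4.00 | 61.7 | 5.0 |
| eta | 8.00 | 42.7 | 1.2 |
| eta | 12.0 | 27.8 | 1.3 |
| eta | 20.0 | 11.6 | 0.9 |
| gamma | 1.50 | 51.1 | 38.7 |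
| gamma | 3.00 | 51.1 | 20.7 |
| gamma | 6.00 | 41.6 | 9.4 |
| gamma | 10.0 | 27.2 | 5.0 |
| gamma | 20.0 | 9.3 | 0.3 |

(each reading ± 1 percentage point)

- the analysis behind the earlier runs scatters by 1 percentage point, standard deviation
- steps thought possible: links -> over-reaction product; first end groups + second end groups -> links + by-product; second end groups -> decomposed reagent; first end groups + by-product -> side product

1. which flask leads in amount of links, in percent of the first end groups charged ("all alike" within 1.5 percentage points) (Wednesday's / Sunday's / Saturday's / all alike)
2. how much links is there at the end, in percent of the first end groups charged: Wednesday's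
3. how much links is there at the end, in percent of the first end groups charged: Sunday's
4. how much links is there at the end, in percent of the first end groups charged: Saturday's

In the eta run, first end groups stand at 1.2% by 8.00 min, and links then fall from 42.7% to 11.6% at 20.0 min. I read from this a first-order loss kL = 0.109 min⁻¹, the turnover rate of links: a link that has waited a time Δt has passed N = kL·Δt turnovers, and e^−N of such links survive.

The bench rule treats a batch as a pulse. Delta's first end groups fall to 44.7% by 2.50 min, which is shorter than the lifetime of links, so I date the links of Saturday's flask, delta's recipe, to that moment. The survivors are then 8.69% of those made. Delta's 17.0% at 15.0 min carries forward to 5.74%, so I reckon M = 66.1% of links made, roughly.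

The pulse stops at the feed: kL·tf = 2.17 turnovers, more than one. Averaging over steady formation, followed by the tail after the feed, gives a survival of 23.7%, and with the same M, Wednesday's holds 15.7%. In Sunday's flask second end groups wait while first end groups arrive over 20 min, and their decomposition is among the steps thought possible, so I carry no M over to that flask and expect Sunday's below Wednesday's, without a figure.

The forecast gives Wednesday's the lead, with 15% for Wednesday's, 3.9% for Sunday's and 5.6% for Saturday's: “links form late, so they have less time to decay”.

The flasks give 15.3% for Wednesday's, 4.59% for Sunday's and 5.36% for Saturday's, so Wednesday's leads.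

    links → over-reaction product (k = 0.110 min⁻¹)
    first end groups + second end groups → links + by-product (k = 4.00 M⁻¹ min⁻¹)
    second end groups → decomposed reagent (k = 0.140 min⁻¹)
    first end groups + by-product → side product (k = 0.970 M⁻¹ min⁻¹)

In Sunday's flask, decomposition gives second end groups a half-life of 4.95 min throughout, against 14 min by the step to links at 3.20 min, so at that moment decomposition is the faster; at 25.0 min the step to links has 2.5 min and is the faster. By 2.50 min, 41% of that decomposition's turnover up to 25 min lies behind. Sunday's links stand at 7.70% at 20.0 min, with second end groups at 0.362% of their charge, and kL carries this to 4.46% against the 4.59% found. Left until 1.0 h, the same flask holds 0.0984%, where counting turnovers from 4.59% gives 0.103%.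

(The data are simulated for substances that don't exist; noise was put on by code.)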